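**Plan**
- Retrosynthesis: the phenol is unmasked last. The side-chain C2'–C3' bond (CH2–CH=) is cut into a chromen-2-ylethylzinc reagent and the ring A (E)-alkenyl iodide. The pyran is cut at C4–C4a to an aryl propargyl ether, whose O1–aryl bond comes from SNAr and whose alkyne comes from an epoxy chloride fragmentation.
- Forward order: acyclic (S)-propargylic carbinol, then the aryl ether, then the pyran ring (gold, C4–C4a). Ring A is made separately from the enone and its ring is never opened. The chain is joined last by Negishi coupling.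
- Enabling feature: the benzo ring is a hydroquinone, with O1 and the oxygen on C6 para to each other. The two carbons ortho to O1 are therefore equivalent and either can become C4a. The C3=C4 alkene of the 2H-pyran ring is exactly what addition of an aryl C–H across a C≡C delivers.
- Stereochemistry: C2 (S) is set by Sharpless epoxidation with L-(+)-tartrate; its C–O bond is not broken in the fragmentation, the SNAr or the ring closure. Ring A C1 (S) comes from CBS reduction of the enone followed by suprafacial Johnson–Claisen transfer. The E alkene comes from syn-carboalumination.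

Key step: step 9

Step 1
Reactants: 1 but-3-yn-1-ol
Product: 2 (but-3-yn-1-yloxy)triisopropylsilane
Conditions: TIPSCl, imidazole, DMF, 0 °C to rt
Reagents that add atoms: triisopropylsilyl chloride, CC(C)[Si](Cl)(C(C)C)C(C)C
Why: Silyl ether protection of a primary alcohol; the bulky TIPS group is chosen because it should not migrate to the tertiary alkoxide generated in step 6.

Step 2
Reactants: 2 (but-3-yn-1-yloxy)triisopropylsilane
Product: 5 (E)-3-methyl-5-(triisopropylsilyloxy)pent-2-en-1-ol, via alkenylalane 3 (not isolated), via lithium alkenylaluminate 4 (not isolated)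
Conditions: Me3Al, Cp2ZrCl2 (0.25 equiv), CH2Cl2, 0 °C to rt; excess Me3Al removed in vacuo; n-BuLi, hexane/THF, −78 °C; (CH2O)n, −78 °C to rt
Reagents that add atoms: trimethylaluminium, C[Al](C)C; paraformaldehyde (source of formaldehyde), C=O
Why: Zirconium-catalysed Negishi carboalumination adds methyl and aluminium syn across the terminal alkyne with aluminium on the terminal carbon, and hydroxymethylation of the derived aluminate with formaldehyde proceeds with retention, fixing the E trisubstituted alkene.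

Step 3
Reactants: 5 (E)-3-methyl-5-(triisopropylsilyloxy)pent-2-en-1-ol
Product: 6 {(2S,3S)-3-methyl-3-[2-(triisopropylsilyloxy)ethyl]oxiran-2-yl}methanol
Conditions: Ti(OiPr)4 (10 mol%), L-(+)-diethyl tartrate (12 mol%), t-BuOOH, 4 Å MS, CH2Cl2, −20 °C
Reagents that add atoms: tert-butyl hydroperoxide, CC(C)(C)OO
Why: Sharpless asymmetric epoxidation of an E trisubstituted allylic alcohol; L-(+)-tartrate should give the (2S,3S)-epoxide, as it does with geraniol, which has the same substitution pattern, and this sets the future C2 of the chromene.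

Step 4
Reactants: 6 {(2S,3S)-3-methyl-3-[2-(triisopropylsilyloxy)ethyl]oxiran-2-yl}methanol
Product: 7 {2-[(2S,3R)-3-(chloromethyl)-2-methyloxiran-2-yl]ethoxy}triisopropylsilane
Conditions: PPh3, CCl4, NaHCO3, reflux
Reagents that add atoms: carbon tetrachloride, ClC(Cl)(Cl)Cl
Why: Appel chlorination of the primary alcohol occurs at the CH2 carbon only, so both epoxide centres keep their geometry (the descriptor of the CH carbon changes only because CH2Cl outranks the ring carbon).

Step 5
Reactants: 7 {2-[(2S,3R)-3-(chloromethyl)-2-methyloxiran-2-yl]ethoxy}triisopropylsilane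
Product: 8 (S)-3-methyl-5-(triisopropylsilyloxy)pent-1-yn-3-ol
Conditions: n-BuLi (3.3 equiv), THF, −78 to −30 °C; then H2O
Reagents that add atoms: none
Why: Base-induced fragmentation of a 2,3-epoxy chloride (lithiation at CH2Cl, β-elimination that opens the epoxide, then loss of HCl from the chloroalkene) gives the terminal propargylic alcohol without breaking the tertiary C–O bond, so the S configuration is carried over.

Step 6
Reactants: 8 (S)-3-methyl-5-(triisopropylsilyloxy)pent-1-yn-3-ol, 9 4-fluorobenzaldehyde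
Product: 10 (S)-4-{[3-methyl-5-(triisopropylsilyloxy)pent-1-yn-3-yl]oxy}benzaldehyde
Conditions: KN(SiMe3)2 (1.0 equiv), THF, 0 °C; then 9, THF/DMF, 0 °C to rt
Reagents that add atoms: none
Why: SNAr (addition–elimination) of the potassium tertiary alkoxide at the fluorine-bearing carbon activated by the para-formyl group; the carbinol C–O bond is not involved, so configuration is retained.

Step 7
Reactants: 10 (S)-4-{[3-methyl-5-(triisopropylsilyloxy)pent-1-yn-3-yl]oxy}benzaldehyde
Product: 12 (S)-4-{[3-methyl-5-(triisopropylsilyloxy)pent-1-yn-3-yl]oxy}phenol, via aryl formate 11 (not isolated)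
Conditions: mCPBA, CH2Cl2, 0 °C to rt; then K2CO3 (cat.), MeOH, 0 °C
Reagents that add atoms: meta-chloroperoxybenzoic acid, OOC(=O)c1cccc(Cl)c1
Why: Baeyer–Villiger (Dakin-type) oxidation of a para-alkoxybenzaldehyde with aryl migration gives the formate, which is methanolysed to the hydroquinone monoether; the terminal alkyne and both ethers are inert to the peracid at this temperature.

Step 8
Reactants: 12 (S)-4-{[3-methyl-5-(triisopropylsilyloxy)pent-1-yn-3-yl]oxy}phenol
Product: 13 (S)-4-{[3-methyl-5-(triisopropylsilyloxy)pent-1-yn-3-yl]oxy}phenyl pivalate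
Conditions: PivCl, Et3N, DMAP (cat.), CH2Cl2, 0 °C to rt
Reagents that add atoms: pivaloyl chloride, CC(C)(C)C(=O)Cl
Why: Acylation of the phenol (esterification); the pivalate should survive HF, zinc and palladium, and para to O1 it lowers the nucleophilicity of the ortho carbons no more than a halogen would.

Step 9
Reactants: 13 (S)-4-{[3-methyl-5-(triisopropylsilyloxy)pent-1-yn-3-yl]oxy}phenyl pivalate
Product: 14 (S)-2-methyl-2-[2-(triisopropylsilyloxy)ethyl]-2H-chromen-6-yl pivalate
Conditions: Ph3PAuNTf2 (3 mol%), 4 Å MS, CH2Cl2, 0 °C to rt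
Reagents that add atoms: none
Why: The monovalent gold cation binds the terminal alkyne, the aryl carbon ortho to O1 attacks the terminal alkyne carbon anti to gold, the arenium ion rearomatises and protodeauration places hydrogen on C3, leaving the C3=C4 alkene. The closest known reaction type is the gold- or platinum-catalysed intramolecular hydroarylation of aryl propargyl ethers, 1,1-disubstituted ones included, to 2H-chromenes. The pyran ring closes in the 6-endo-dig mode by forming C4–C4a. No stereocentre is created, and C2 should stay S because the O1–C2 bond is a spectator, whereas the thermal propargyl Claisen route would pass through an achiral ortho-quinone methide. The step needs 6-endo over 5-exo closure and no ionisation of the tertiary propargylic ether; the terminal alkyne, the fully substituted C2, an acid-free phosphine–gold triflimide at low temperature and molecular sieves favour both. The two carbons ortho to O1 are equivalent, so only one regioisomer can form, and the side-chain oxygen is silylated so that it cannot add to the activated alkyne.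

Step 10
Reactants: 14 (S)-2-methyl-2-[2-(triisopropylsilyloxy)ethyl]-2H-chromen-6-yl pivalate
Product: 15 (S)-2-(2-hydroxyethyl)-2-methyl-2H-chromen-6-yl pivalate
Conditions: HF·pyridine, pyridine, THF, 0 °C to rt
Reagents that add atoms: none
Why: Fluoride desilylation under buffered acidic conditions removes the primary alkyl TIPS ether, while the aryl pivalate, the tertiary allylic aryl ether and the styrene-type alkene should be inert.

Step 11
Reactants: 15 (S)-2-(2-hydroxyethyl)-2-methyl-2H-chromen-6-yl pivalate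
Product: 16 (S)-2-(2-iodoethyl)-2-methyl-2H-chromen-6-yl pivalate
Conditions: I2, PPh3, imidazole, CH2Cl2, 0 °C to rt
Reagents that add atoms: iodine, II
Why: Appel-type iodination of a primary alcohol through the alkoxyphosphonium salt (SN2 at CH2), leaving the quaternary C2 untouched.

Step 12
Reactants: 17 2,4,4-trimethylcyclohex-2-en-1-one
Product: 18 (R)-2,4,4-trimethylcyclohex-2-en-1-ol
Conditions: (S)-2-methyl-CBS-oxazaborolidine [(S)-1-methyl-3,3-diphenyltetrahydro-1H,3H-pyrrolo[1,2-c][1,3,2]oxazaborole] (0.1 equiv), BH3·SMe2, THF, −20 °C; MeOH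
Reagents that add atoms: none
Why: Corey–Bakshi–Shibata reduction; with the 2-methylalkenyl arm acting as the larger group (as phenyl does in acetophenone), the (S)-catalyst should deliver hydride to the face that gives the (R)-allylic alcohol.

Step 13
Reactants: 18 (R)-2,4,4-trimethylcyclohex-2-en-1-ol, 19 triethyl orthoacetate
Product: 21 ethyl 2-[(S)-2,6,6-trimethylcyclohex-2-en-1-yl]acetate, via ketene acetal 20 (not isolated)
Conditions: EtCO2H (cat.), neat 19, 140 °C, EtOH distilled off
Reagents that add atoms: none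
Why: Johnson–Claisen rearrangement; within the ring the [3,3] shift is suprafacial, so the new C–C bond forms at the old C3 on the face the C1–O bond leaves, turning (R)-carbinol into the (S)-ring stereocentre and moving the alkene to the 2,3-position.

Step 14
Reactants: 21 ethyl 2-[(S)-2,6,6-trimethylcyclohex-2-en-1-yl]acetate
Product: 22 2-[(S)-2,6,6-trimethylcyclohex-2-en-1-yl]ethan-1-ol
Conditions: LiAlH4, Et2O, 0 °C
Reagents that add atoms: none
Why: Hydride reduction of an ester to the primary alcohol; the trisubstituted alkene and the stereocentre are untouched.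

Step 15
Reactants: 22 2-[(S)-2,6,6-trimethylcyclohex-2-en-1-yl]ethan-1-ol
Product: 23 (S)-6-(2-iodoethyl)-1,5,5-trimethylcyclohex-1-ene
Conditions: I2, PPh3, imidazole, CH2Cl2, 0 °C to rt
Reagents that add atoms: iodine, II
Why: Appel-type iodination of the primary alcohol (SN2 at CH2).

Step 16
Reactants: 23 (S)-6-(2-iodoethyl)-1,5,5-trimethylcyclohex-1-ene
Product: 24 (S)-6-(but-3-yn-1-yl)-1,5,5-trimethylcyclohex-1-ene
Conditions: LiC≡CH·H2NCH2CH2NH2, DMSO, 10 °C to rt
Reagents that add atoms: lithium acetylide–ethylenediamine complex, [Li]C#C.NCCN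
Why: SN2 alkylation of lithium acetylide by a primary iodide in DMSO, where substitution should dominate over elimination.

Step 17
Reactants: 24 (S)-6-(but-3-yn-1-yl)-1,5,5-trimethylcyclohex-1-ene
Product: 26 (S)-6-[(E)-4-iodo-3-methylbut-3-en-1-yl]-1,5,5-trimethylcyclohex-1-ene, via alkenylalane 25 (not isolated)
Conditions: Me3Al, Cp2ZrCl2 (0.25 equiv), CH2Cl2, 0 °C to rt; then I2, THF, −30 to 0 °C
Reagents that add atoms: trimethylaluminium, C[Al](C)C; iodine, II
Why: Negishi carboalumination (syn addition of methyl and aluminium, aluminium on the terminal carbon) followed by iodinolysis with retention gives the E alkenyl iodide; the hindered ring alkene does not react.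

Step 18
Reactants: 16 (S)-2-(2-iodoethyl)-2-methyl-2H-chromen-6-yl pivalate, 26 (S)-6-[(E)-4-iodo-3-methylbut-3-en-1-yl]-1,5,5-trimethylcyclohex-1-ene
Product: 28 (S)-2-methyl-2-{(E)-4-methyl-6-[(S)-2,6,6-trimethylcyclohex-2-en-1-yl]hex-3-en-1-yl}-2H-chromen-6-yl pivalate, via alkylzinc iodide 27 (not isolated)
Conditions: 16, Zn dust (activated with BrCH2CH2Br and Me3SiCl), LiCl, THF, 30 °C; then 26, Pd(PPh3)4 (5 mol%), THF, rt to 45 °C
Reagents that add atoms: none
Why: LiCl-assisted insertion of zinc into the primary C–I bond, then Negishi sp3–sp2 cross-coupling on zerovalent palladium, which retains the E geometry of the alkenyl iodide and tolerates the aryl ester.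

Step 19
Reactants: 28 (S)-2-methyl-2-{(E)-4-methyl-6-[(S)-2,6,6-trimethylcyclohex-2-en-1-yl]hex-3-en-1-yl}-2H-chromen-6-yl pivalate
Product: 29 (S)-2-methyl-2-{(E)-4-methyl-6-[(S)-2,6,6-trimethylcyclohex-2-en-1-yl]hex-3-en-1-yl}-2H-chromen-6-ol (CNP0309797.1)
Conditions: LiAlH4, THF, 0 °C; aq. NH4Cl
Reagents that add atoms: none
Why: Reductive cleavage of the aryl pivalate by hydride (ester reduction) frees the phenol under non-oxidising conditions; the three alkenes and both stereocentres are inert.

**Compound list**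
1 | but-3-yn-1-ol | C#CCCO | starting material
2 | (but-3-yn-1-yloxy)triisopropylsilane | C#CCCO[Si](C(C)C)(C(C)C)C(C)C | intermediate
3 | dimethyl[(E)-2-methyl-4-(triisopropylsilyloxy)but-1-en-1-yl]alane | C[Al](C)/C=C(\C)CCO[Si](C(C)C)(C(C)C)C(C)C | intermediate (not isolated)
4 | lithium butyldimethyl[(E)-2-methyl-4-(triisopropylsilyloxy)but-1-en-1-yl]aluminate | [Li+].CCCC[Al-](C)(C)/C=C(\C)CCO[Si](C(C)C)(C(C)C)C(C)C | intermediate (not isolated)
5 | (E)-3-methyl-5-(triisopropylsilyloxy)pent-2-en-1-ol | OC/C=C(\C)CCO[Si](C(C)C)(C(C)C)C(C)C | intermediate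
6 | {(2S,3S)-3-methyl-3-[2-(triisopropylsilyloxy)ethyl]oxiran-2-yl}methanol | OC[C@@H]1O[C@@]1(C)CCO[Si](C(C)C)(C(C)C)C(C)C | intermediate
7 | {2-[(2S,3R)-3-(chloromethyl)-2-methyloxiran-2-yl]ethoxy}triisopropylsilane | ClC[C@@H]1O[C@@]1(C)CCO[Si](C(C)C)(C(C)C)C(C)C | intermediate
8 | (S)-3-methyl-5-(triisopropylsilyloxy)pent-1-yn-3-ol | CC(C)[Si](C(C)C)(C(C)C)OCC[C@@](O)(C)C#C | intermediate
9 | 4-fluorobenzaldehyde | O=Cc1ccc(F)cc1 | starting material
10 | (S)-4-{[3-methyl-5-(triisopropylsilyloxy)pent-1-yn-3-yl]oxy}benzaldehyde | CC(C)[Si](C(C)C)(C(C)C)OCC[C@@](Oc1ccc(C=O)cc1)(C)C#C | intermediate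
11 | (S)-4-{[3-methyl-5-(triisopropylsilyloxy)pent-1-yn-3-yl]oxy}phenyl formate | CC(C)[Si](C(C)C)(C(C)C)OCC[C@@](Oc1ccc(OC=O)cc1)(C)C#C | intermediate (not isolated)
12 | (S)-4-{[3-methyl-5-(triisopropylsilyloxy)pent-1-yn-3-yl]oxy}phenol | CC(C)[Si](C(C)C)(C(C)C)OCC[C@@](Oc1ccc(O)cc1)(C)C#C | intermediate
13 | (S)-4-{[3-methyl-5-(triisopropylsilyloxy)pent-1-yn-3-yl]oxy}phenyl pivalate | CC(C)[Si](C(C)C)(C(C)C)OCC[C@@](Oc1ccc(OC(=O)C(C)(C)C)cc1)(C)C#C | intermediate (key-step precursor)
14 | (S)-2-methyl-2-[2-(triisopropylsilyloxy)ethyl]-2H-chromen-6-yl pivalate | CC(C)[Si](C(C)C)(C(C)C)OCC[C@@]1(C)C=Cc2cc(OC(=O)C(C)(C)C)ccc2O1 | intermediate (key-step product)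
15 | (S)-2-(2-hydroxyethyl)-2-methyl-2H-chromen-6-yl pivalate | OCC[C@@]1(C)C=Cc2cc(OC(=O)C(C)(C)C)ccc2O1 | intermediate
16 | (S)-2-(2-iodoethyl)-2-methyl-2H-chromen-6-yl pivalate | ICC[C@@]1(C)C=Cc2cc(OC(=O)C(C)(C)C)ccc2O1 | intermediate
17 | 2,4,4-trimethylcyclohex-2-en-1-one | CC1=CC(C)(C)CCC1=O | starting material
18 | (R)-2,4,4-trimethylcyclohex-2-en-1-ol | CC1=CC(C)(C)CC[C@H]1O | intermediate
19 | triethyl orthoacetate | CC(OCC)(OCC)OCC | starting material
20 | 1-ethoxy-1-{[(R)-2,4,4-trimethylcyclohex-2-en-1-yl]oxy}ethene (mixed ketene acetal) | CC1=CC(C)(C)CC[C@H]1OC(=C)OCC | intermediate (not isolated)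
21 | ethyl 2-[(S)-2,6,6-trimethylcyclohex-2-en-1-yl]acetate | CCOC(=O)C[C@@H]1C(C)=CCCC1(C)C | intermediate
22 | 2-[(S)-2,6,6-trimethylcyclohex-2-en-1-yl]ethan-1-ol | OCC[C@@H]1C(C)=CCCC1(C)C | intermediate
23 | (S)-6-(2-iodoethyl)-1,5,5-trimethylcyclohex-1-ene | ICC[C@@H]1C(C)=CCCC1(C)C | intermediate
24 | (S)-6-(but-3-yn-1-yl)-1,5,5-trimethylcyclohex-1-ene | C#CCC[C@@H]1C(C)=CCCC1(C)C | intermediate
25 | dimethyl{(E)-2-methyl-4-[(S)-2,6,6-trimethylcyclohex-2-en-1-yl]but-1-en-1-yl}alane | C[Al](C)/C=C(\C)CC[C@@H]1C(C)=CCCC1(C)C | intermediate (not isolated)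
26 | (S)-6-[(E)-4-iodo-3-methylbut-3-en-1-yl]-1,5,5-trimethylcyclohex-1-ene | I/C=C(\C)CC[C@@H]1C(C)=CCCC1(C)C | intermediate
27 | iodo{2-[(S)-2-methyl-6-(pivaloyloxy)-2H-chromen-2-yl]ethyl}zinc | I[Zn]CC[C@@]1(C)C=Cc2cc(OC(=O)C(C)(C)C)ccc2O1 | intermediate (not isolated)
28 | (S)-2-methyl-2-{(E)-4-methyl-6-[(S)-2,6,6-trimethylcyclohex-2-en-1-yl]hex-3-en-1-yl}-2H-chromen-6-yl pivalate | CC1=CCCC(C)(C)[C@@H]1CC/C(C)=C/CC[C@@]1(C)C=Cc2cc(OC(=O)C(C)(C)C)ccc2O1 | intermediate
29 | (S)-2-methyl-2-{(E)-4-methyl-6-[(S)-2,6,6-trimethylcyclohex-2-en-1-yl]hex-3-en-1-yl}-2H-chromen-6-ol | CC1=CCCC(C)(C)[C@@H]1CC/C(C)=C/CC[C@@]1(C)C=Cc2cc(O)ccc2O1 | target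

**Step count**
Total: 19 steps. Longest linear sequence: 13 steps (steps 1–11, 18, 19); the ring A branch is steps 12–17.

**Steps most likely to fail**

Step 9. Closure may go 5-exo to benzofuran-type products. The gold catalyst, or adventitious acid, may also ionise the tertiary propargylic C–O bond, eroding the enantiomeric purity at C2 or cleaving the ether. The fallback closes the pyran by olefin metathesis at C3=C4 instead; it sets out from 8 and returns at 14. Semihydrogenation of 8 over Lindlar catalyst (Pd/CaCO3 poisoned with Pb(OAc)2, quinoline, H2) should give (S)-3-methyl-5-(triisopropylsilyloxy)pent-1-en-3-ol F1. Its potassium alkoxide (KN(SiMe3)2, THF) should displace fluoride from 5-bromo-2-fluorobenzaldehyde to give (S)-5-bromo-2-{[3-methyl-5-(triisopropylsilyloxy)pent-1-en-3-yl]oxy}benzaldehyde F2. Wittig methylenation (Ph3P=CH2) gives (S)-{[3-(4-bromo-2-vinylphenoxy)-3-methylpent-4-en-1-yl]oxy}triisopropylsilane F3. Ring-closing metathesis with the second-generation Grubbs catalyst (H2IMes)(PCy3)Cl2Ru=CHPh in CH2Cl2 at 40 °C should give (S)-[2-(6-bromo-2-methyl-2H-chromen-2-yl)ethoxy]triisopropylsilane F4, with no bond to C2 broken. Bromine–lithium exchange (n-BuLi, −78 °C), B(OMe)3 and H2O2/NaOH give (S)-2-methyl-2-[2-(triisopropylsilyloxy)ethyl]-2H-chromen-6-ol F5, and pivaloylation (PivCl, Et3N, DMAP) gives 14.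

Step 6. The hindered tertiary alkoxide may substitute slowly while the formyl group is consumed by carbonyl addition of alkoxide or traces of acetylide and by base-promoted disproportionation. The fallback uses a nitrile as the activating group; it sets out from 8 and returns at 10. The same potassium alkoxide and 4-fluorobenzonitrile (THF, 0 °C to rt) should give (S)-4-{[3-methyl-5-(triisopropylsilyloxy)pent-1-yn-3-yl]oxy}benzonitrile F6. Reduction with i-Bu2AlH (toluene, −78 °C) and mild aqueous acid hydrolysis of the aldimine then give aldehyde 10.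

Step 18. Zinc insertion may be incomplete, the alkylzinc may be protonated, or β-hydride elimination may follow transmetalation. The fallback reverses the polarity of the coupling; it sets out from 26 and 16 and returns at 28. Iodine–lithium exchange on 26 (t-BuLi, Et2O, −78 °C) gives {(E)-2-methyl-4-[(S)-2,6,6-trimethylcyclohex-2-en-1-yl]but-1-en-1-yl}lithium F7. ZnCl2 converts it into chloro{(E)-2-methyl-4-[(S)-2,6,6-trimethylcyclohex-2-en-1-yl]but-1-en-1-yl}zinc F8. F8 is coupled with the alkyl iodide 16 as the electrophile (Pd2(dba)3, P(c-C5H9)3, N-methylimidazole, THF/NMP, 80 °C), with retention of alkene geometry, to give 28.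

**Further compounds**
F1 | step 9 | (S)-3-methyl-5-(triisopropylsilyloxy)pent-1-en-3-ol | CC(C)[Si](C(C)C)(C(C)C)OCC[C@@](O)(C)C=C
F2 | step 9 | (S)-5-bromo-2-{[3-methyl-5-(triisopropylsilyloxy)pent-1-en-3-yl]oxy}benzaldehyde | CC(C)[Si](C(C)C)(C(C)C)OCC[C@@](Oc1ccc(Br)cc1C=O)(C)C=C
F3 | step 9 | (S)-{[3-(4-bromo-2-vinylphenoxy)-3-methylpent-4-en-1-yl]oxy}triisopropylsilane | CC(C)[Si](C(C)C)(C(C)C)OCC[C@@](Oc1ccc(Br)cc1C=C)(C)C=C
F4 | step 9 | (S)-[2-(6-bromo-2-methyl-2H-chromen-2-yl)ethoxy]triisopropylsilane | CC(C)[Si](C(C)C)(C(C)C)OCC[C@@]1(C)C=Cc2cc(Br)ccc2O1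
F5 | step 9 | (S)-2-methyl-2-[2-(triisopropylsilyloxy)ethyl]-2H-chromen-6-ol | CC(C)[Si](C(C)C)(C(C)C)OCC[C@@]1(C)C=Cc2cc(O)ccc2O1
F6 | step 6 | (S)-4-{[3-methyl-5-(triisopropylsilyloxy)pent-1-yn-3-yl]oxy}benzonitrile | CC(C)[Si](C(C)C)(C(C)C)OCC[C@@](Oc1ccc(C#N)cc1)(C)C#C
F7 | step 18 | {(E)-2-methyl-4-[(S)-2,6,6-trimethylcyclohex-2-en-1-yl]but-1-en-1-yl}lithium | [Li]/C=C(\C)CC[C@@H]1C(C)=CCCC1(C)C
F8 | step 18 | chloro{(E)-2-methyl-4-[(S)-2,6,6-trimethylcyclohex-2-en-1-yl]but-1-en-1-yl}zinc | Cl[Zn]/C=C(\C)CC[C@@H]1C(C)=CCCC1(C)C
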